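**Remark (assumption):** the target has no stereocentre, and its C2–C1' axis is flanked on the benzofuran side only by O1 and C3–H of a five-membered ring, so it should rotate freely at room temperature; the compound is treated as achiral and no enantiocontrol is planned.

**Numbering used throughout:** 1 ethoxyacetylene; 2 prenyl bromide; 3 lithium ethoxyacetylide; 4 prenylated ynol ether; 5 prenylketene; 6 3-ethoxy-2,4-diprenylcyclobutenone; 7 benzofuran-6-ol; 8 its TIPS ether; 9 the 2-lithio derivative of 8; 10 carbinol adduct; 11 3-benzofuranyl-2,4-diprenylcyclobutenone; 12 chloroacetaldehyde dimethyl acetal; 13 sodium methoxyacetylide; 14 methoxyacetylene; 15 vinylketene; 16 4-vinylcyclobutenone; 17 dienylketene; 18 cyclohexadienone; 19 silyl-protected target; 20 target.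

## Analysis of the target

The target (C25H28O4) is a 2-arylbenzofuran: a benzofuran (O1, C2, C3, C3a–C7a) with a free OH at C6, joined through C2 to C1' of a pentasubstituted benzene ring (C1'–C6'). That ring carries prenyl groups at C2' and C6', OH at C3', OMe at C5' and its only hydrogen at C4'. There is no stereocentre, so the difficulty is entirely constitutional. The feature the plan is tied to is ring C1'–C6': it is a resorcinol monomethyl ether with H on the carbon between the two oxygens (C4'), and the three contiguous carbon substituents on the far side (C6' prenyl, C1' benzofuranyl, C2' prenyl) have identical outer members. Without the C4'H–C5'(OMe) unit, the ring is therefore a four-carbon unit (C3', C2', C1', C6') with equal substituents at both ends. The ortho-prenylphenol unit (C2' prenyl next to C3'–OH) cyclizes to a 2,2-dimethylchroman under acid and to chromenes or dihydrofurans under oxidants. Benzofuran C3 is nucleophilic, and the C5' methyl ether must survive while two phenols end up free, so late Lewis-acid dealkylations are excluded. The synthesis is hard for three reasons: the prenyl groups sit at the two positions flanking the biaryl bond rather than at C4', which aromatic substitution prefers; the C2–C1' bond is doubly ortho-substituted; and OH and OMe must be told apart on a ring that is otherwise symmetric about the C1'···C4' axis.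

## Retrosynthetic reasoning

**20 ⇒ 19.** Only the silyl ether on the benzofuran C6 oxygen is removed. The group is needed earlier because a free phenol would quench the organolithium 9 and would acylate on the ketene intermediates of the key step. It is removed under buffered, non-acidic conditions so that the ortho-prenylphenol is not cyclized.

**19 ⇒ 11 + 14 (key disconnection).** The arene bonds C3'–C4' and C5'–C6' are cut. The two-carbon unit C4'H–C5'(OMe) leaves as methoxyacetylene 14, and C3' is reconnected to C6', which gives the four-membered ring of cyclobutenone 11 with C3' as its carbonyl carbon. The cut is placed here because the 3-alkoxyphenol pattern with H between the oxygens is exactly what the union of a vinylketene with a terminal alkoxyacetylene delivers. The carbene–alkyne benzannulations would give the para-dioxygenated pattern and do not fit. What is gained: the C3'–OH comes from the ketene carbonyl and the C5'–OMe from 14, so the two oxygens are differentiated by mechanism. Both prenyl groups and the benzofuran are placed before the ring exists, so no aromatic substitution is ever performed on ring C1'–C6'. The forward reaction has to open 11 to vinylketene 15, capture it with 14 regioselectively in the presence of two trisubstituted alkenes, and carry the adduct 16 through a second ring opening to 17 and a 6π closure to 18 and then 19.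

**11 ⇒ 6 + 9.** The future biaryl bond C2–C1' is cut at a stage where C1' is still C3 of a cyclobutenone. It is made by 1,2-addition of the 2-lithiobenzofuran 9 to the carbonyl of vinylogous ester 6, followed by hydrolytic 1,3-transposition. The hindered bond is thus formed as a carbonyl addition, not as a cross-coupling between two ortho-substituted aromatic partners. Because both C2 and C4 of 6 bear prenyl, the transposition has only one constitutional outcome. 9 comes from 8 by C2 lithiation, and 8 from commercial 7 by silylation.

**6 ⇒ 4 + 4 (through 5).** The four-membered ring of 6 is cut into ketene 5 and ynol ether 4 (a [2+2] retron). Ketene 5 is itself generated from 4 by thermal retro-ene fragmentation of the O-ethyl group. The pseudo-symmetry of the target thus becomes real economy: one C9 building block is used twice and supplies all four ring carbons of 6 and both prenyl groups.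

**4 ⇒ 1 + 2.** The C(sp)–C(sp3) bond is cut; forward, acetylide 3 (from 1) is alkylated with 2 at the primary allylic carbon.

**14 ⇒ 12.** Methoxyacetylene is traced to the commercial chloroacetal 12 by twofold base-induced elimination through 13, because 14 is volatile and best prepared fresh.

## Alternatives that were turned down

**Alternative 1:** The textbook disconnection cuts the furan ring at O1–C2 and C3–C3a. Forward, aryl alkyne A1 and iodophenol A2 are joined by a palladium/copper alkynylation, and the coupled intermediate closes 5-endo-dig in the same pot. It was turned down because A1 already contains the whole problem. Its pentasubstituted ring needs two prenyl groups on either side of the alkyne, introduced by iterative directed metalations or rearrangements that compete with the more reactive C4' position. Its OH/OMe differentiation needs a statistical mono-alkylation or extra protecting-group steps. The alkyne of A1 is flanked by two ortho prenyl groups, which slows both the coupling and the ring closure. An acetal protecting group on C3'–O would have to be removed with acid next to a prenyl group. The step count to A1 alone is expected to exceed that of the whole chosen route.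

**Alternative 2:** The biomimetic late-stage prenylation cuts both C2'–CH2 and C6'–CH2 bonds. Forward, the unprenylated arylbenzofuran A3 is C-prenylated twice with 2 (phenoxide C-alkylation or acid-mediated Friedel–Crafts alkylation). It was turned down on regiochemical grounds. In A3 the most nucleophilic carbon of the aryl ring is C4' (ortho to both oxygens), and C5 and C7 (ortho to the C6–OH) and C3 of the benzofuran compete as well. The target needs substitution only at the two most hindered positions, and one of them (C6') is ortho to OMe and para to OH, so it cannot be reached by an ortho-selective phenoxide alkylation or a Claisen rearrangement from the C3' oxygen. Acidic conditions would also cyclize the first prenyl group onto the neighbouring OH.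

**Alternative 3:** The stilbene route copies the presumed biosynthesis of 2-arylbenzofurans and cuts only O1–C2. Forward, the 2-hydroxystilbene A4 is closed oxidatively (iodine(III), iodine/base or palladium(II)) to the benzofuran. It was turned down because it forms the easiest bond of the molecule and leaves the pentasubstituted ring untouched: A4 needs the same ring as A1, plus an olefination at a carbon flanked by two prenyl groups. The oxidants that effect the closure are also the ones that convert ortho-prenylphenols into chromenes and dihydrobenzofurans, and A4 contains one such unit beside three free phenols.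

Key step: step 6

## Route

Step 1
Reactants: 1 ethoxyacetylene; 2 prenyl bromide (1-bromo-3-methylbut-2-ene)
Product: 4 1-ethoxy-5-methylhex-4-en-1-yne, via lithium ethoxyacetylide 3 (not isolated)
Conditions: n-BuLi, THF, −78 °C; then 2, DMPU, −78 °C → rt; NaHCO3 work-up, distillation
Reagents that add atoms: none
Why: Alkylation of a lithium alkoxyacetylide with a primary allylic bromide in a dipolar co-solvent (SN2) is a standard route to 1-alkoxyalk-1-ynes; the unhindered primary carbon of 2 favours direct over allylic-transposed substitution.

Step 2
Reactants: 4 1-ethoxy-5-methylhex-4-en-1-yne (two molecules)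
Product: 6 3-ethoxy-2,4-bis(3-methylbut-2-en-1-yl)cyclobut-2-en-1-one (racemic), via prenylketene 5 (not isolated)
Conditions: toluene (2 M), reflux (110 °C), N2 sweep
Reagents that add atoms: none
Why: 1-Ethoxyalk-1-ynes are known to lose ethene by a thermal retro-ene reaction to give the aldoketene, which is trapped by unchanged ynol ether in a regioselective [2+2] cycloaddition (ketene carbonyl carbon to the alkyl-bearing alkyne carbon) to give 2,4-dialkyl-3-ethoxycyclobutenones. The prenyl alkenes should be spectators, because an unactivated alkene is a far poorer ketenophile than an ynol ether and the one-carbon tether in 5 rules out intramolecular capture.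

Step 3
Reactants: 7 benzofuran-6-ol
Product: 8 (1-benzofuran-6-yloxy)tri(propan-2-yl)silane
Conditions: TIPSCl, imidazole, DMF, rt
Reagents that add atoms: chlorotri(propan-2-yl)silane (TIPSCl), CC(C)[Si](Cl)(C(C)C)C(C)C
Why: Standard silylation of a phenol; the bulky triisopropylsilyl ether is chosen to survive n-BuLi, dilute acid and heating at 110 °C and to leave under fluoride without acid.

Step 4
Reactants: 8 (1-benzofuran-6-yloxy)tri(propan-2-yl)silane; 6 3-ethoxy-2,4-bis(3-methylbut-2-en-1-yl)cyclobut-2-en-1-one
Product: 11 2,4-bis(3-methylbut-2-en-1-yl)-3-[6-(triisopropylsilyloxy)-1-benzofuran-2-yl]cyclobut-2-en-1-one (racemic), via 2-lithiobenzofuran 9 (not isolated), via cyclobutenol adduct 10 (not isolated)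
Conditions: n-BuLi, THF, −78 °C; 6, −78 → −20 °C; then 1 M HCl, 0 °C → rt
Reagents that add atoms: water, O
Why: C2 lithiation of benzofurans by n-BuLi is standard, and 1,2-addition of an aryllithium to a 3-alkoxycyclobutenone followed by acid hydrolysis (ionization of the carbinol, water attack at the ethoxy-bearing carbon, loss of ethanol) is the established 1,3-carbonyl transposition to 3-substituted cyclobutenones. Because C2 and C4 of 6 both carry prenyl, only one constitution can result; the C4 centre stays racemic and is erased in step 6.

Step 5
Reactants: 12 2-chloro-1,1-dimethoxyethane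
Product: 14 methoxyacetylene, via sodium methoxyacetylide 13 (not isolated)
Conditions: NaNH2 (3 equiv), liq. NH3, −33 °C; evaporate NH3; cold sat. aq. NaCl; distil (bp ca. 23 °C) into cold toluene
Reagents that add atoms: none
Why: Twofold amide-induced elimination (HCl, then methanol) from an α-chloroacetal followed by protonation of the acetylide is the classical preparation of alkoxyacetylenes; 14 is kept as a cold toluene solution and used directly.

Step 6
Reactants: 11 2,4-bis(3-methylbut-2-en-1-yl)-3-[6-(triisopropylsilyloxy)-1-benzofuran-2-yl]cyclobut-2-en-1-one; 14 methoxyacetylene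
Product: 19 5-methoxy-2,4-bis(3-methylbut-2-en-1-yl)-3-[6-(triisopropylsilyloxy)-1-benzofuran-2-yl]phenol, via vinylketene 15 (not isolated), via vinylcyclobutenone 16 (not isolated), via dienylketene 17 (not isolated), via cyclohexadienone 18 (not isolated)
Conditions: 14 (4 equiv), toluene (0.3 M), sealed tube, 80 °C then 110 °C
Reagents that add atoms: none
Why: Heating should open 11 by a reversible conrotatory 4π electrocyclic reaction to vinylketene 15, with the C4 prenyl group turning outward. The ketene C=C of 15 is then captured by 14 in a [2+2] cycloaddition: the electrophilic ketene carbon (future C3') bonds to the unsubstituted, nucleophilic alkyne carbon (future C4'), and the prenyl-bearing ketene carbon (future C6') bonds to the methoxy-bearing carbon (future C5'), closing the four-membered ring of 16. A second 4π opening of 16 gives dienylketene 17, whose thermal disrotatory 6π electrocyclization joins the ketene carbon to the prenyl-bearing vinyl terminus (the C3'–C2' bond) and closes the six-membered ring as dienone 18; enolization gives phenol 19. The closest known reaction type is the cyclobutenone–alkoxyacetylene benzannulation (Danheiser benzannulation), which is established for alkyl- and aryl-substituted cyclobutenones. No stereocentre is formed in 19, since the centres of 11, 16 and 18 are erased on aromatization, so only constitutional selectivity is needed. The regiochemistry (OH at C3' from the ketene carbonyl, OMe at C5', H at C4') follows from the polarity of ketene and ynol ether and is not opposed by sterics because the alkyne terminus is unsubstituted; as both flanking groups are prenyl, either numbering of 11 leads to the same arene. Chemoselectivity for 14 over the two trisubstituted alkenes and the benzofuran C2=C3 bond rests on the much higher ketenophilicity of an ynol ether, on its excess, and on the outward rotation that holds the C4 prenyl alkene away from the ketene. 14 has no O-alkyl β-hydrogen and so cannot fragment by the retro-ene path used in step 2.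

Step 7
Reactants: 19 5-methoxy-2,4-bis(3-methylbut-2-en-1-yl)-3-[6-(triisopropylsilyloxy)-1-benzofuran-2-yl]phenol
Product: 20 2-[3-hydroxy-5-methoxy-2,6-bis(3-methylbut-2-en-1-yl)phenyl]-1-benzofuran-6-ol (target)
Conditions: TBAF, AcOH (1.2 equiv each), THF, 0 °C → rt
Reagents that add atoms: none
Why: Fluoride cleavage of an aryl silyl ether; buffering with acetic acid keeps the medium neither basic nor acidic enough to cyclize the C2' prenyl group onto the C3' hydroxyl, and the methyl ether and alkenes are untouched.

## Compound list

1 | ethoxyacetylene (ethoxyethyne) | CCOC#C | starting material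
2 | prenyl bromide (1-bromo-3-methylbut-2-ene) | CC(C)=CCBr | starting material
3 | lithium ethoxyacetylide | [Li]C#COCC | intermediate (not isolated)
4 | 1-ethoxy-5-methylhex-4-en-1-yne | CCOC#CCC=C(C)C | intermediate
5 | 5-methylhexa-1,4-dien-1-one (prenylketene) | CC(C)=CCC=C=O | intermediate (not isolated)
6 | 3-ethoxy-2,4-bis(3-methylbut-2-en-1-yl)cyclobut-2-en-1-one (racemic) | CCOC1=C(CC=C(C)C)C(=O)C1CC=C(C)C | intermediate
7 | 1-benzofuran-6-ol | Oc1ccc2ccoc2c1 | starting material
8 | (1-benzofuran-6-yloxy)tri(propan-2-yl)silane | CC(C)[Si](Oc1ccc2ccoc2c1)(C(C)C)C(C)C | intermediate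
9 | [6-(triisopropylsilyloxy)-1-benzofuran-2-yl]lithium | [Li]c1cc2ccc(O[Si](C(C)C)(C(C)C)C(C)C)cc2o1 | intermediate (not isolated)
10 | 3-ethoxy-2,4-bis(3-methylbut-2-en-1-yl)-1-[6-(triisopropylsilyloxy)-1-benzofuran-2-yl]cyclobut-2-en-1-ol (mixture of diastereomers, racemic) | CCOC1=C(CC=C(C)C)C(O)(c2cc3ccc(O[Si](C(C)C)(C(C)C)C(C)C)cc3o2)C1CC=C(C)C | intermediate (not isolated)
11 | 2,4-bis(3-methylbut-2-en-1-yl)-3-[6-(triisopropylsilyloxy)-1-benzofuran-2-yl]cyclobut-2-en-1-one (racemic) | O=C1C(CC=C(C)C)=C(c2cc3ccc(O[Si](C(C)C)(C(C)C)C(C)C)cc3o2)C1CC=C(C)C | intermediate
12 | 2-chloro-1,1-dimethoxyethane (chloroacetaldehyde dimethyl acetal) | COC(CCl)OC | starting material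
13 | sodium methoxyacetylide | [Na]C#COC | intermediate (not isolated)
14 | methoxyacetylene (methoxyethyne) | COC#C | intermediate
15 | (3Z)-7-methyl-2-(3-methylbut-2-en-1-yl)-3-[6-(triisopropylsilyloxy)-1-benzofuran-2-yl]octa-1,3,6-trien-1-one (vinylketene, outward rotamer) | O=C=C(CC=C(C)C)/C(c1cc2ccc(O[Si](C(C)C)(C(C)C)C(C)C)cc2o1)=C/CC=C(C)C | intermediate (not isolated)
16 | 3-methoxy-4-(3-methylbut-2-en-1-yl)-4-{(1Z)-5-methyl-1-[6-(triisopropylsilyloxy)-1-benzofuran-2-yl]hexa-1,4-dien-1-yl}cyclobut-2-en-1-one (racemic) | COC1=CC(=O)C1(CC=C(C)C)/C(c2cc3ccc(O[Si](C(C)C)(C(C)C)C(C)C)cc3o2)=C/CC=C(C)C | intermediate (not isolated)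
17 | (3E,5Z)-3-methoxy-9-methyl-4-(3-methylbut-2-en-1-yl)-5-[6-(triisopropylsilyloxy)-1-benzofuran-2-yl]deca-1,3,5,8-tetraen-1-one (dienylketene) | O=C=C/C(OC)=C(/CC=C(C)C)\C(c1cc2ccc(O[Si](C(C)C)(C(C)C)C(C)C)cc2o1)=C\CC=C(C)C | intermediate (not isolated)
18 | 3-methoxy-4,6-bis(3-methylbut-2-en-1-yl)-5-[6-(triisopropylsilyloxy)-1-benzofuran-2-yl]cyclohexa-2,4-dien-1-one (racemic) | COC1=CC(=O)C(CC=C(C)C)C(c2cc3ccc(O[Si](C(C)C)(C(C)C)C(C)C)cc3o2)=C1CC=C(C)C | intermediate (not isolated)
19 | 5-methoxy-2,4-bis(3-methylbut-2-en-1-yl)-3-[6-(triisopropylsilyloxy)-1-benzofuran-2-yl]phenol | COc1cc(O)c(CC=C(C)C)c(-c2cc3ccc(O[Si](C(C)C)(C(C)C)C(C)C)cc3o2)c1CC=C(C)C | intermediate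
20 | 2-[3-hydroxy-5-methoxy-2,6-bis(3-methylbut-2-en-1-yl)phenyl]-1-benzofuran-6-ol | COc1cc(O)c(CC=C(C)C)c(-c2cc3ccc(O)cc3o2)c1CC=C(C)C | target

## Step count and risk

Total step count: 7. Longest linear sequence: 5 steps (1 → 2 → 4 → 6 → 7); steps 3 and 5 are one-step branches.

**Step 6 (key step).** The most likely failure is that bimolecular capture of the vinylketene at its fully substituted carbon is slower than its unimolecular escape routes. These are intramolecular [2+2] addition of the ketene to the C4 prenyl alkene after inward rotation, and ketene dimerization. O-acylation of the product phenol by the ketene may also occur; a brief basic methanolysis of the crude product would reverse it, and any loss of the silyl group there is harmless because step 7 removes it anyway. The fallback changes how the prenyl groups are introduced, so that no trisubstituted alkene is present during the ketene cascade. It sets out from 1 and comes back at 19. 1 is lithiated as in step 1 and alkylated with allyl bromide to 1-ethoxypent-4-en-1-yne F1. F1 is refluxed in toluene as in step 2 to give 3-ethoxy-2,4-di(prop-2-en-1-yl)cyclobut-2-en-1-one F2. Addition of 9 and acid hydrolysis as in step 4 give 2,4-di(prop-2-en-1-yl)-3-[6-(triisopropylsilyloxy)-1-benzofuran-2-yl]cyclobut-2-en-1-one F3. Benzannulation of F3 with 14 gives 5-methoxy-2,4-di(prop-2-en-1-yl)-3-[6-(triisopropylsilyloxy)-1-benzofuran-2-yl]phenol F4, whose monosubstituted alkenes are much poorer ketenophiles. A twofold olefin cross-metathesis with 2-methylbut-2-ene (ruthenium carbene catalyst, 40 °C) then converts both allyl groups into prenyl groups and gives 19.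

**Step 1.** The alkoxyacetylide is a weak nucleophile, so alkylation may be slow and may be accompanied by allylic-transposed substitution; the ynol ether may also be lost by hydration on isolation. The fallback builds the ynol ether from an ester instead of by acetylide alkylation. It sets out from 2 and comes back at 4. The lithium enolate of ethyl acetate (LDA, THF, −78 °C) is alkylated with 2 to give ethyl 5-methylhex-4-enoate F5. Its enolate is trapped with diethyl chlorophosphate as diethyl 1-ethoxy-5-methylhexa-1,4-dien-1-yl phosphate F6, and elimination of the phosphate with t-BuLi at −78 °C gives 4.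

**Step 2.** At the temperature needed for the retro-ene reaction the ketene may be consumed by dimerization, or the product may react further with the ynol ether after opening of its own ring. The fallback generates the ketene separately at low temperature by dehydrohalogenation. It sets out from 4, used only as the ketenophile, and comes back at 6. Purchased 5-methylhex-4-enoic acid F7 is converted with oxalyl chloride and catalytic DMF into 5-methylhex-4-enoyl chloride F8. F8 is added slowly to 4 and triethylamine in dichloromethane at 0 °C → rt, so that ketene 5 forms in the presence of excess 4 and gives 6.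

**Step 4.** Proton transfer from C4–H of 6 to the aryllithium may compete with 1,2-addition, and the acidic hydrolysis may be incomplete or may begin to remove the silyl group. The fallback makes the C2–C1' bond by cross-coupling instead of carbonyl addition. It sets out from 6 and comes back at 11. Mild aqueous acid hydrolysis of the vinylogous ester gives 3-hydroxy-2,4-bis(3-methylbut-2-en-1-yl)cyclobut-2-en-1-one F9, which is symmetric, so only one enol derivative is possible. Triflic anhydride and triethylamine give 2,4-bis(3-methylbut-2-en-1-yl)-3-oxocyclobut-1-en-1-yl trifluoromethanesulfonate F10. 9 is transmetalated with zinc chloride to chloro[6-(triisopropylsilyloxy)-1-benzofuran-2-yl]zinc F11, and a palladium(0)-catalysed Negishi coupling of F10 with F11 gives 11.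

## Further compounds

F1 | step 6 | 1-ethoxypent-4-en-1-yne | CCOC#CCC=C
F2 | step 6 | 3-ethoxy-2,4-di(prop-2-en-1-yl)cyclobut-2-en-1-one (racemic) | CCOC1=C(CC=C)C(=O)C1CC=C
F3 | step 6 | 2,4-di(prop-2-en-1-yl)-3-[6-(triisopropylsilyloxy)-1-benzofuran-2-yl]cyclobut-2-en-1-one (racemic) | O=C1C(CC=C)=C(c2cc3ccc(O[Si](C(C)C)(C(C)C)C(C)C)cc3o2)C1CC=C
F4 | step 6 | 5-methoxy-2,4-di(prop-2-en-1-yl)-3-[6-(triisopropylsilyloxy)-1-benzofuran-2-yl]phenol | COc1cc(O)c(CC=C)c(-c2cc3ccc(O[Si](C(C)C)(C(C)C)C(C)C)cc3o2)c1CC=C
F5 | step 1 | ethyl 5-methylhex-4-enoate | CCOC(=O)CCC=C(C)C
F6 | step 1 | diethyl 1-ethoxy-5-methylhexa-1,4-dien-1-yl phosphate (E/Z mixture) | CCOC(=CCC=C(C)C)OP(=O)(OCC)OCC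
F7 | step 2 | 5-methylhex-4-enoic acid | CC(C)=CCCC(=O)O
F8 | step 2 | 5-methylhex-4-enoyl chloride | CC(C)=CCCC(=O)Cl
F9 | step 4 | 3-hydroxy-2,4-bis(3-methylbut-2-en-1-yl)cyclobut-2-en-1-one (racemic) | OC1=C(CC=C(C)C)C(=O)C1CC=C(C)C
F10 | step 4 | 2,4-bis(3-methylbut-2-en-1-yl)-3-oxocyclobut-1-en-1-yl trifluoromethanesulfonate (racemic) | O=C1C(CC=C(C)C)=C(OS(=O)(=O)C(F)(F)F)C1CC=C(C)C
F11 | step 4 | chloro[6-(triisopropylsilyloxy)-1-benzofuran-2-yl]zinc | Cl[Zn]c1cc2ccc(O[Si](C(C)C)(C(C)C)C(C)C)cc2o1
A1 | alternative 1 | 3-ethynyl-1-methoxy-5-(methoxymethoxy)-2,4-bis(3-methylbut-2-en-1-yl)benzene | C#Cc1c(CC=C(C)C)c(OCOC)cc(OC)c1CC=C(C)C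
A2 | alternative 1 | 2-iodo-5-(triisopropylsilyloxy)phenol | Oc1cc(O[Si](C(C)C)(C(C)C)C(C)C)ccc1I
A3 | alternative 2 | 2-(3-hydroxy-5-methoxyphenyl)-1-benzofuran-6-ol | COc1cc(O)cc(-c2cc3ccc(O)cc3o2)c1
A4 | alternative 3 | 4-{(E)-2-[3-hydroxy-5-methoxy-2,6-bis(3-methylbut-2-en-1-yl)phenyl]ethenyl}benzene-1,3-diol | COc1cc(O)c(CC=C(C)C)c(/C=C/c2ccc(O)cc2O)c1CC=C(C)C
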